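Retrosynthesis: the benzoate C–O bond and the O4 protecting group are removed first, then C1'–C2' and C3'–CH3 are cut in one operation, giving a C11 dienyne, a 3-(chloromethyl)coumarin and AlMe3.
Enabling feature: the E-trisubstituted C2'=C3' alkene, whose C1' methylene sits on C3 of the pyranone ring and whose C3' carries a methyl group; this is the pattern left by syn methylmetalation of a terminal alkyne and capture at a CH2Cl carbon.
The dienyne is cut at C4'–C5' (propargyl anion plus allylic chloride) back to geranyl acetate, whose terminal E-methyl group is oxidised to carry the future benzoate oxygen.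
Forward: geranyl acetate to dienyne 9 (six steps); 4-chloro-3-formylcoumarin to chloride 14 (three steps); union in step 10; three end-group steps. No ring is formed, the benzopyranone being bought intact.
Stereochemistry: there are no stereocentres; 6'E comes from geranyl acetate, 10'E from the E-selective SeO2 oxidation, 2'E from syn methylalumination and stereoretentive coupling.

Key step: step 10

Remark: primed locants run along the side chain from the methylene on coumarin C3 (C1') to the oxygenated terminus (C12'). The 2-(trimethylsilyl)ethyl ether on O4 is assumed to fragment with fluoride about as readily as a 2-(trimethylsilyl)ethyl ester, because coumarin-4-olate is a carboxylate-like leaving group.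

Step 1
Reactants: 1 geranyl acetate
Product: 2 (2E,6E)-8-hydroxy-3,7-dimethylocta-2,6-dien-1-yl acetate
Conditions: SeO2 (cat.), t-BuOOH, salicylic acid (cat.), CH2Cl2, 0 °C → rt, stopped at partial conversion
Reagents that add atoms: tert-butyl hydroperoxide, CC(C)(C)OO (net oxygen source, relayed through SeO2, O=[Se]=O)
Why: Riley allylic oxidation (ene reaction, then [2,3]-sigmatropic shift) should attack the E-methyl group of the electron-rich terminal alkene and give the E-allylic alcohol, the 2,3-alkene being deactivated by the allylic acetate.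

Step 2
Reactants: 2 (2E,6E)-8-hydroxy-3,7-dimethylocta-2,6-dien-1-yl acetate
Product: 3 (2E,6E)-8-[(tert-butyldimethylsilyl)oxy]-3,7-dimethylocta-2,6-dien-1-yl acetate
Conditions: TBSCl, imidazole, DMF, rt
Reagents that add atoms: tert-butyldimethylsilyl chloride, CC(C)(C)[Si](C)(C)Cl
Why: Imidazole-promoted silylation of an unhindered primary alcohol is routine and leaves the acetate untouched.

Step 3
Reactants: 3 (2E,6E)-8-[(tert-butyldimethylsilyl)oxy]-3,7-dimethylocta-2,6-dien-1-yl acetate
Product: 4 (2E,6E)-8-[(tert-butyldimethylsilyl)oxy]-3,7-dimethylocta-2,6-dien-1-ol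
Conditions: K2CO3 (cat.), MeOH, rt
Reagents that add atoms: none
Why: Base-catalysed transesterification removes the acetate, while a primary TBS ether is stable to K2CO3 in methanol.

Step 4
Reactants: 4 (2E,6E)-8-[(tert-butyldimethylsilyl)oxy]-3,7-dimethylocta-2,6-dien-1-ol
Product: 5 tert-butyl{[(2E,6E)-8-chloro-2,6-dimethylocta-2,6-dien-1-yl]oxy}dimethylsilane
Conditions: PPh3, CCl4, reflux
Reagents that add atoms: carbon tetrachloride, ClC(Cl)(Cl)Cl
Why: The Appel reaction converts a primary allylic alcohol into the chloride by SN2 displacement of the alkoxyphosphonium ion under neutral conditions, so neither allylic transposition nor silyl ether loss is expected.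

Step 5
Reactants: 6 1-(trimethylsilyl)propyne; 5 tert-butyl{[(2E,6E)-8-chloro-2,6-dimethylocta-2,6-dien-1-yl]oxy}dimethylsilane
Product: 8 tert-butyl{[(2E,6E)-2,6-dimethyl-11-(trimethylsilyl)undeca-2,6-dien-10-yn-1-yl]oxy}dimethylsilane, via 3-lithio-1-(trimethylsilyl)propyne 7 (not isolated)
Conditions: 6, n-BuLi, THF, −78 → −20 °C; then 5, −78 °C → rt
Reagents that add atoms: none
Why: Propargylic lithiation followed by SN2 alkylation of the primary allylic chloride should form C4'–C5', the C-silyl group steering the ambident anion to its propargylic carbon and the unhindered chloride favouring direct over allylic substitution, so both alkene geometries are retained.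

Step 6
Reactants: 8 tert-butyl{[(2E,6E)-2,6-dimethyl-11-(trimethylsilyl)undeca-2,6-dien-10-yn-1-yl]oxy}dimethylsilane
Product: 9 tert-butyl{[(2E,6E)-2,6-dimethylundeca-2,6-dien-10-yn-1-yl]oxy}dimethylsilane
Conditions: K2CO3, MeOH, rt
Reagents that add atoms: none
Why: Methanolytic protodesilylation of the alkynyl C–Si bond is much faster than cleavage of the Si–O bond of the TBS ether under these mildly basic conditions.

Step 7
Reactants: 10 4-chloro-3-formylcoumarin (4-chloro-2-oxo-2H-chromene-3-carbaldehyde); 11 2-(trimethylsilyl)ethanol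
Product: 12 2-oxo-4-[2-(trimethylsilyl)ethoxy]-2H-chromene-3-carbaldehyde
Conditions: Et3N, MeCN, 0 °C → rt
Reagents that add atoms: none
Why: Addition–elimination (vinylogous acyl substitution) at C4, activated by both the lactone carbonyl and the 3-formyl group, should replace chloride by the alkoxy group.

Step 8
Reactants: 12 2-oxo-4-[2-(trimethylsilyl)ethoxy]-2H-chromene-3-carbaldehyde
Product: 13 3-(hydroxymethyl)-4-[2-(trimethylsilyl)ethoxy]-2H-chromen-2-one
Conditions: NaBH4, CeCl3·7H2O, MeOH–THF, −40 → 0 °C
Reagents that add atoms: none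
Why: Luche reduction should reduce the aldehyde in the 1,2-sense, the cerium-modified borohydride avoiding conjugate attack at C4 and leaving the lactone intact.

Step 9
Reactants: 13 3-(hydroxymethyl)-4-[2-(trimethylsilyl)ethoxy]-2H-chromen-2-one
Product: 14 3-(chloromethyl)-4-[2-(trimethylsilyl)ethoxy]-2H-chromen-2-one
Conditions: PPh3, NCS, THF, 0 °C → rt; used promptly
Reagents that add atoms: N-chlorosuccinimide, O=C1CCC(=O)N1Cl
Why: Appel-type chlorination with PPh3 and NCS converts the primary allylic alcohol into the chloride without free acid, which should spare the 2-(trimethylsilyl)ethyl enol ether.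

Step 10
Reactants: 9 tert-butyl{[(2E,6E)-2,6-dimethylundeca-2,6-dien-10-yn-1-yl]oxy}dimethylsilane; 14 3-(chloromethyl)-4-[2-(trimethylsilyl)ethoxy]-2H-chromen-2-one; 15 trimethylaluminium
Product: 17 3-[(2E,6E,10E)-12-[(tert-butyldimethylsilyl)oxy]-3,7,11-trimethyldodeca-2,6,10-trien-1-yl]-4-[2-(trimethylsilyl)ethoxy]-2H-chromen-2-one, via E-alkenyldimethylalane 16 (not isolated)
Conditions: 9, AlMe3, Cp2ZrCl2 (cat.), ClCH2CH2Cl, rt; volatiles (excess AlMe3) removed in vacuo, residue taken up in THF; then 14, NiCl2(PPh3)2 (cat.)/n-BuLi, THF, 0 °C → rt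
Reagents that add atoms: trimethylaluminium (15), C[Al](C)C
Why: Cp2ZrCl2-activated AlMe3 should add methyl and aluminium across the terminal alkyne of 9 in a syn fashion, methyl going to the internal carbon (Negishi carboalumination), to give the E-alkenyldimethylalane 16 and with it the C3'–CH3 bond. Zerovalent nickel, generated from NiCl2(PPh3)2 and n-BuLi, then inserts into the activated C–Cl bond of 14, the alkenyl group passes from aluminium to nickel, and reductive elimination forms C1'–C2' with retention of alkene geometry; the closest known reaction type is the nickel-catalysed coupling of alkenylalanes with benzylic chlorides and chloromethylquinones. No ring is closed and no stereocentre is created; the only stereochemical element, the 2'E alkene, is fixed by the syn addition and its regiochemistry and is carried through the coupling unchanged. The step needs attack at the CH2Cl carbon and not at C4 or the lactone carbonyl, which fast oxidative addition into the allylic, benzylic-type chloride and the removal of excess AlMe3 before the coupling should secure, while the remote trisubstituted alkenes and both silyl ethers are inert to the alane.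

Step 11
Reactants: 17 3-[(2E,6E,10E)-12-[(tert-butyldimethylsilyl)oxy]-3,7,11-trimethyldodeca-2,6,10-trien-1-yl]-4-[2-(trimethylsilyl)ethoxy]-2H-chromen-2-one
Product: 18 3-[(2E,6E,10E)-12-hydroxy-3,7,11-trimethyldodeca-2,6,10-trien-1-yl]-4-[2-(trimethylsilyl)ethoxy]-2H-chromen-2-one
Conditions: AcOH–THF–H2O (3:1:1), rt
Reagents that add atoms: none
Why: Acid-catalysed hydrolysis of the unhindered primary TBS ether should proceed under conditions too mild to hydrolyse the vinylogous ester at C4 or to protonate the trisubstituted alkenes.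

Step 12
Reactants: 18 3-[(2E,6E,10E)-12-hydroxy-3,7,11-trimethyldodeca-2,6,10-trien-1-yl]-4-[2-(trimethylsilyl)ethoxy]-2H-chromen-2-one
Product: 19 (2E,6E,10E)-2,6,10-trimethyl-12-{2-oxo-4-[2-(trimethylsilyl)ethoxy]-2H-chromen-3-yl}dodeca-2,6,10-trien-1-yl benzoate
Conditions: BzCl, pyridine, DMAP (cat.), CH2Cl2, 0 °C → rt
Reagents that add atoms: benzoyl chloride, O=C(Cl)c1ccccc1
Why: DMAP-catalysed acylation (nucleophilic acyl substitution) benzoylates the only free hydroxyl group.

Step 13
Reactants: 19 (2E,6E,10E)-2,6,10-trimethyl-12-{2-oxo-4-[2-(trimethylsilyl)ethoxy]-2H-chromen-3-yl}dodeca-2,6,10-trien-1-yl benzoate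
Product: 20 E-omega-benzoyloxyferulenol, (2E,6E,10E)-12-(4-hydroxy-2-oxo-2H-chromen-3-yl)-2,6,10-trimethyldodeca-2,6,10-trien-1-yl benzoate
Conditions: Bu4NF, THF, 0 °C → rt; cold dilute aq. HCl work-up
Reagents that add atoms: none
Why: Fluoride attack on the trimethylsilyl group triggers a Peterson-type β-fragmentation that expels ethene and the stabilised coumarin-4-olate, which should proceed under conditions that leave the primary benzoate in place.

Compound list
1 | geranyl acetate | CC(C)=CCC/C(C)=C/COC(C)=O | starting material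
2 | (2E,6E)-8-hydroxy-3,7-dimethylocta-2,6-dien-1-yl acetate | CC(=O)OC/C=C(\C)CC/C=C(\C)CO | intermediate
3 | (2E,6E)-8-[(tert-butyldimethylsilyl)oxy]-3,7-dimethylocta-2,6-dien-1-yl acetate | CC(=O)OC/C=C(\C)CC/C=C(\C)CO[Si](C)(C)C(C)(C)C | intermediate
4 | (2E,6E)-8-[(tert-butyldimethylsilyl)oxy]-3,7-dimethylocta-2,6-dien-1-ol | OC/C=C(\C)CC/C=C(\C)CO[Si](C)(C)C(C)(C)C | intermediate
5 | tert-butyl{[(2E,6E)-8-chloro-2,6-dimethylocta-2,6-dien-1-yl]oxy}dimethylsilane | ClC/C=C(\C)CC/C=C(\C)CO[Si](C)(C)C(C)(C)C | intermediate
6 | 1-(trimethylsilyl)propyne | CC#C[Si](C)(C)C | starting material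
7 | 3-lithio-1-(trimethylsilyl)propyne | [Li]CC#C[Si](C)(C)C | intermediate (not isolated)
8 | tert-butyl{[(2E,6E)-2,6-dimethyl-11-(trimethylsilyl)undeca-2,6-dien-10-yn-1-yl]oxy}dimethylsilane | C/C(=C\CCC#C[Si](C)(C)C)CC/C=C(\C)CO[Si](C)(C)C(C)(C)C | intermediate
9 | tert-butyl{[(2E,6E)-2,6-dimethylundeca-2,6-dien-10-yn-1-yl]oxy}dimethylsilane | C/C(=C\CCC#C)CC/C=C(\C)CO[Si](C)(C)C(C)(C)C | intermediate
10 | 4-chloro-3-formylcoumarin (4-chloro-2-oxo-2H-chromene-3-carbaldehyde) | O=Cc1c(Cl)c2ccccc2oc1=O | starting material
11 | 2-(trimethylsilyl)ethanol | OCC[Si](C)(C)C | starting material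
12 | 2-oxo-4-[2-(trimethylsilyl)ethoxy]-2H-chromene-3-carbaldehyde | O=Cc1c(OCC[Si](C)(C)C)c2ccccc2oc1=O | intermediate
13 | 3-(hydroxymethyl)-4-[2-(trimethylsilyl)ethoxy]-2H-chromen-2-one | OCc1c(OCC[Si](C)(C)C)c2ccccc2oc1=O | intermediate
14 | 3-(chloromethyl)-4-[2-(trimethylsilyl)ethoxy]-2H-chromen-2-one | ClCc1c(OCC[Si](C)(C)C)c2ccccc2oc1=O | intermediate
15 | trimethylaluminium | C[Al](C)C | starting material
16 | [(1E,5E,9E)-11-[(tert-butyldimethylsilyl)oxy]-2,6,10-trimethylundeca-1,5,9-trien-1-yl]dimethylalane | C/C(=C\CC/C(C)=C/[Al](C)C)CC/C=C(\C)CO[Si](C)(C)C(C)(C)C | intermediate (not isolated)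
17 | 3-[(2E,6E,10E)-12-[(tert-butyldimethylsilyl)oxy]-3,7,11-trimethyldodeca-2,6,10-trien-1-yl]-4-[2-(trimethylsilyl)ethoxy]-2H-chromen-2-one | C/C(=C\CC/C(C)=C/Cc1c(OCC[Si](C)(C)C)c2ccccc2oc1=O)CC/C=C(\C)CO[Si](C)(C)C(C)(C)C | intermediate
18 | 3-[(2E,6E,10E)-12-hydroxy-3,7,11-trimethyldodeca-2,6,10-trien-1-yl]-4-[2-(trimethylsilyl)ethoxy]-2H-chromen-2-one | C/C(=C\CC/C(C)=C/Cc1c(OCC[Si](C)(C)C)c2ccccc2oc1=O)CC/C=C(\C)CO | intermediate
19 | (2E,6E,10E)-2,6,10-trimethyl-12-{2-oxo-4-[2-(trimethylsilyl)ethoxy]-2H-chromen-3-yl}dodeca-2,6,10-trien-1-yl benzoate | C/C(=C\CC/C(C)=C/Cc1c(OCC[Si](C)(C)C)c2ccccc2oc1=O)CC/C=C(\C)COC(=O)c1ccccc1 | intermediate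
20 | E-omega-benzoyloxyferulenol, (2E,6E,10E)-12-(4-hydroxy-2-oxo-2H-chromen-3-yl)-2,6,10-trimethyldodeca-2,6,10-trien-1-yl benzoate | C/C(=C\CC/C(C)=C/Cc1c(O)c2ccccc2oc1=O)CC/C=C(\C)COC(=O)c1ccccc1 | target

Total step count: 13.
Longest linear sequence: 10 steps (steps 1–6 and 10–13, from geranyl acetate); the coumarin branch (steps 7–9) joins at step 10.

Steps most likely to fail

Step 10. Methyl transfer from aluminium to the chloromethyl carbon may compete with alkenyl transfer, the Lewis-acidic alane may ionise chloride 14 before nickel inserts, or the chloride may homocouple. The fallback reverses the polarity of the two partners and sets out from 9 and 14. Alane 16, made from 9 as in step 10, would be quenched with I2 in THF at −30 °C to give tert-butyl{[(2E,6E,10E)-11-iodo-2,6,10-trimethylundeca-2,6,10-trien-1-yl]oxy}dimethylsilane F1, which can be purified and its geometry checked. Chloride 14 would be treated with zinc dust and LiCl in THF at 0 °C to give {[2-oxo-4-[2-(trimethylsilyl)ethoxy]-2H-chromen-3-yl]methyl}zinc chloride F2. Negishi coupling of F1 with F2 under Pd(PPh3)4 in THF at rt should form the same C1'–C2' bond with retention at the alkenyl carbon and return to the route at 17.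

Step 9. The doubly activated chloride may ionise during its formation or on silica, leading to hydrolysis, self-condensation or loss of the O4 group. The fallback replaces the halide by a stable ester and the nickel coupling by a π-allylpalladium coupling, and sets out from 13. Ac2O and pyridine in CH2Cl2 would give {2-oxo-4-[2-(trimethylsilyl)ethoxy]-2H-chromen-3-yl}methyl acetate F3, which should be storable. F3 would then be coupled with alane 16 under Pd(PPh3)4 in THF, the palladium-catalysed allylic substitution of alkenylalanes known for allylic acetates. This bypasses 14 and returns to the route at 17.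

Step 13. Fragmentation of the silylethyl ether may be slow, and the forcing conditions then needed would let basic fluoride hydrolyse or transfer the benzoate. The fallback deprotects before any ester is present and sets out from 17. Excess Bu4NF in THF at 40 °C, followed by dilute acid work-up, would remove both silyl groups to give 4-hydroxy-3-[(2E,6E,10E)-12-hydroxy-3,7,11-trimethyldodeca-2,6,10-trien-1-yl]-2H-chromen-2-one F4. Excess BzCl in pyridine would give 3-[(2E,6E,10E)-12-(benzoyloxy)-3,7,11-trimethyldodeca-2,6,10-trien-1-yl]-2-oxo-2H-chromen-4-yl benzoate F5. One equivalent of pyrrolidine in CH2Cl2 at 0 °C should cleave only the activated enol benzoate at O4, a vinylogous mixed anhydride, and after acidification return to the route at the target 20.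

Further compounds
F1 | step 10 | tert-butyl{[(2E,6E,10E)-11-iodo-2,6,10-trimethylundeca-2,6,10-trien-1-yl]oxy}dimethylsilane | C/C(=C\CC/C(C)=C/I)CC/C=C(\C)CO[Si](C)(C)C(C)(C)C
F2 | step 10 | {[2-oxo-4-[2-(trimethylsilyl)ethoxy]-2H-chromen-3-yl]methyl}zinc chloride | Cl[Zn]Cc1c(OCC[Si](C)(C)C)c2ccccc2oc1=O
F3 | step 9 | {2-oxo-4-[2-(trimethylsilyl)ethoxy]-2H-chromen-3-yl}methyl acetate | CC(=O)OCc1c(OCC[Si](C)(C)C)c2ccccc2oc1=O
F4 | step 13 | 4-hydroxy-3-[(2E,6E,10E)-12-hydroxy-3,7,11-trimethyldodeca-2,6,10-trien-1-yl]-2H-chromen-2-one | C/C(=C\CC/C(C)=C/Cc1c(O)c2ccccc2oc1=O)CC/C=C(\C)CO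
F5 | step 13 | 3-[(2E,6E,10E)-12-(benzoyloxy)-3,7,11-trimethyldodeca-2,6,10-trien-1-yl]-2-oxo-2H-chromen-4-yl benzoate | C/C(=C\CC/C(C)=C/Cc1c(OC(=O)c2ccccc2)c2ccccc2oc1=O)CC/C=C(\C)COC(=O)c1ccccc1
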